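The route rests on recognising C6–C12 (chain numbered from exocyclic C6 on ring carbon C5 of the furanone out to C18) as a 2,6-dimethylheptane chain with a twofold axis through C9. The methyl-bearing centres C7 and C11 have the same R sense on either side of the C8–C10 trimethylene, between the tetronic acid ring and the C12–C15 diene. One twofold asymmetric hydrogenation of achiral 2,6-dimethylideneheptanedioic acid, a bis-acrylic acid made from malonate, creates both centres together. The equivalent ends are then told apart by monosilylation: one is grown into the E,Z-diene and furan (Takai olefination, Negishi coupling), the other into the E-ylidene tetronic acid (Ando-type olefination, Dieckmann closure).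

Key step: step 4

Remark (geometry): in the target the exocyclic C5=C6 bond is E, with the chain cis to ring carbon C4, so the olefination must place the chain cis to the ester carbon that becomes C4.
Remark (ligand sense): the R outcome with (R)-BINAP is assumed by analogy with 2-arylacrylic acids, where the (S)-ligand gives the (S)-acid; it is to be confirmed at the diol stage, and the antipodal ligand would be used if the sense proved reversed.
Remark (precursor access): the bis-acrylic acid is approached through malonic ester chemistry, because mono-enolates of heptanedioate diesters are prone to Dieckmann ring closure.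

Step 1
Reactants: 1 diethyl malonate; 2 1,3-dibromopropane
Product: 3 tetraethyl pentane-1,1,5,5-tetracarboxylate
Conditions: NaOEt (2.2 equiv), 1 (5 equiv), EtOH, reflux; distillation
Reagents that add atoms: none
Why: Twofold SN2 alkylation (malonic ester synthesis), in which the large excess of sodiomalonate should favour intermolecular displacement of the second bromide over closure to the cyclobutane diester, which is removed by distillation.

Step 2
Reactants: 3 tetraethyl pentane-1,1,5,5-tetracarboxylate
Product: 4 pentane-1,1,5,5-tetracarboxylic acid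
Conditions: KOH, EtOH/H2O, reflux; then HCl, 0 °C
Reagents that add atoms: potassium hydroxide, [K+].[OH-]
Why: Saponification of the four esters, with cold acidification so that the bis-malonic acid is isolated before it can decarboxylate.

Step 3
Reactants: 4 pentane-1,1,5,5-tetracarboxylic acid
Product: 5 2,6-dimethylideneheptanedioic acid
Conditions: Et2NH, 37% aq. CH2O, 0 °C → rt; then 70 °C; HCl (BHT added on isolation)
Reagents that add atoms: formaldehyde, C=O
Why: Mannich aminomethylation of each malonic acid followed by decarboxylative loss of diethylamine, the standard route from monosubstituted malonic acids to 2-substituted acrylic acids, should give the bis-acrylic acid directly.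

Step 4
Reactants: 5 2,6-dimethylideneheptanedioic acid
Product: 6 (2R,6R)-2,6-dimethylheptanedioic acid
Conditions: Ru(OAc)2[(R)-BINAP] (1 mol %), H2 (100 atm), MeOH, 20 °C; recrystallisation
Reagents that add atoms: none
Why: This is a carboxylate-directed asymmetric hydrogenation: each CO2H displaces acetate on divalent ruthenium, the adjacent 1,1-disubstituted alkene coordinates, a Ru–H adds across it to give a five-membered alkylruthenium carboxylate chelate, and hydrogenolysis or protonolysis of the Ru–C bond releases the saturated acid. The closest known reaction type is the Ru(OAc)2(BINAP) hydrogenation of 2-substituted acrylic acids, here run at two sites of one substrate. No ring is closed. C2 and C6 are each set by the ligand alone (catalyst control), the (R)-BINAP enantiomer being chosen for the R sense by analogy with 2-arylacrylic acids. The only selectivity needed is enantioface selectivity at each alkene, and the substrate turns errors into a separable diastereomer: the two acrylic acid termini are identical and three methylenes apart, so they react independently, a wrong-face event at one terminus ends up as the meso diacid, and removal of that diastereomer by recrystallisation (free acid or bis(dicyclohexylammonium) salt) should leave the R,R acid in higher enantiomeric purity than the per-site selectivity. High hydrogen pressure is used to keep hydrogenation ahead of Ru–H migration of the exo-methylene into the chain.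

Step 5
Reactants: 6 (2R,6R)-2,6-dimethylheptanedioic acid
Product: 7 (2R,6R)-2,6-dimethylheptane-1,7-diol
Conditions: BH3·THF, THF, 0 °C → rt; MeOH, then aqueous work-up
Reagents that add atoms: none
Why: Borane reduction of carboxylic acids through acyloxyboranes involves no enolisation, so both α-methyl centres should pass unchanged into the C2-symmetric diol, where the configuration is to be checked.

Step 6
Reactants: 7 (2R,6R)-2,6-dimethylheptane-1,7-diol
Product: 8 (2R,6R)-7-[(tert-butyldimethylsilyl)oxy]-2,6-dimethylheptan-1-ol
Conditions: NaH (1.0 equiv), THF, rt; then TBSCl (1.0 equiv)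
Reagents that add atoms: tert-butyldimethylsilyl chloride, CC(C)(C)[Si](C)(C)Cl
Why: Monosilylation of a symmetric diol through its sparingly soluble monosodium alkoxide; the two ends are homotopic, so either hydroxyl gives the same product, and diol and bis-ether are recycled.

Step 7
Reactants: 8 (2R,6R)-7-[(tert-butyldimethylsilyl)oxy]-2,6-dimethylheptan-1-ol
Product: 9 (2R,6R)-7-[(tert-butyldimethylsilyl)oxy]-2,6-dimethylheptanal
Conditions: Dess–Martin periodinane, pyridine, CH2Cl2, 0 °C → rt; used crude
Reagents that add atoms: none
Why: Dess–Martin oxidation under buffered, near-neutral conditions should give the α-methyl aldehyde without epimerisation, and the silyl ether is inert.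

Step 8
Reactants: 9 (2R,6R)-7-[(tert-butyldimethylsilyl)oxy]-2,6-dimethylheptanal
Product: 10 tert-butyl{[(2R,6R,7E)-8-iodo-2,6-dimethyloct-7-en-1-yl]oxy}dimethylsilane
Conditions: CrCl2, CHI3, THF/1,4-dioxane, 0 °C → rt
Reagents that add atoms: iodoform, IC(I)I
Why: Takai iodo-olefination: the geminal dichromium species formed from CHI3 adds to the aldehyde and eliminates to the E-iodoalkene, under non-basic conditions that should preserve the adjacent methyl centre.

Step 9
Reactants: 11 3-bromofuran; 12 oxetane
Product: 14 3-(furan-3-yl)propan-1-ol, via 3-lithiofuran 13 (not isolated)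
Conditions: n-BuLi, THF, −78 °C; then 12, BF3·OEt2, −78 °C
Reagents that add atoms: none
Why: Bromine–lithium exchange gives 3-lithiofuran, which is kept at −78 °C to avoid isomerisation to the 2-lithio species and opens the BF3-activated oxetane by SN2 attack (Lewis-acid-promoted oxetane opening by an organolithium).

Step 10
Reactants: 14 3-(furan-3-yl)propan-1-ol
Product: 15 3-(3-bromopropyl)furan
Conditions: CBr4, PPh3, CH2Cl2, 0 °C
Reagents that add atoms: carbon tetrabromide, BrC(Br)(Br)Br
Why: Appel bromination of a primary alcohol under neutral conditions that the acid-sensitive furan tolerates.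

Step 11
Reactants: 15 3-(3-bromopropyl)furan; 16 propyne
Product: 20 3-[(4Z)-5-iodo-4-methylpent-4-en-1-yl]furan, via alkylmagnesium bromide 17 (not isolated), via alkylcopper 18 (not isolated), via Z-alkenylcopper 19 (not isolated)
Conditions: Mg, Et2O; CuBr·SMe2, Et2O/Me2S, −45 °C; 16, −25 °C; I2, −50 → 0 °C
Reagents that add atoms: iodine, II
Why: Normant carbocupration: the alkylcopper adds syn across propyne with the alkyl group on the internal carbon and copper on the terminal carbon, cis to the new chain, and iodinolysis with retention should give the Z-iodoalkene.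

Step 12
Reactants: 20 3-[(4Z)-5-iodo-4-methylpent-4-en-1-yl]furan; 10 tert-butyl{[(2R,6R,7E)-8-iodo-2,6-dimethyloct-7-en-1-yl]oxy}dimethylsilane
Product: 23 tert-butyl{[(2R,6R,7E,9Z)-13-(furan-3-yl)-2,6,10-trimethyltrideca-7,9-dien-1-yl]oxy}dimethylsilane, via Z-alkenyllithium 21 (not isolated), via Z-alkenylzinc chloride 22 (not isolated)
Conditions: 20, t-BuLi (2 equiv), Et2O, −78 °C; ZnCl2, THF, −78 → 0 °C; then 10, Pd(PPh3)4 (5 mol %), THF, rt
Reagents that add atoms: none
Why: Iodine–lithium exchange and transmetalation to zinc proceed with retention at the Z-alkenyl carbon, and the Negishi coupling catalysed by zerovalent palladium joins the two sp2 carbons with retention on both sides, which should fix the 7E,9Z-diene.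

Step 13
Reactants: 23 tert-butyl{[(2R,6R,7E,9Z)-13-(furan-3-yl)-2,6,10-trimethyltrideca-7,9-dien-1-yl]oxy}dimethylsilane
Product: 24 (2R,6R,7E,9Z)-13-(furan-3-yl)-2,6,10-trimethyltrideca-7,9-dien-1-ol
Conditions: Bu4NF, THF, 0 °C → rt
Reagents that add atoms: none
Why: Fluoride-induced cleavage of the silyl ether, driven by the strong Si–F bond, leaves the diene and furan untouched.

Step 14
Reactants: 24 (2R,6R,7E,9Z)-13-(furan-3-yl)-2,6,10-trimethyltrideca-7,9-dien-1-ol
Product: 25 (2R,6R,7E,9Z)-13-(furan-3-yl)-2,6,10-trimethyltrideca-7,9-dienal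
Conditions: Dess–Martin periodinane, pyridine, CH2Cl2, 0 °C; used crude
Reagents that add atoms: none
Why: Buffered Dess–Martin oxidation is mild enough for the furan and the diene and should not epimerise the α-methyl aldehyde.

Step 15
Reactants: 26 ethyl glyoxylate; 27 diphenyl phosphite
Product: 29 ethyl 2-(diphenoxyphosphoryl)-2-(propanoyloxy)acetate, via hydroxyphosphonate 28 (not isolated)
Conditions: toluene, 60 °C; then EtCOCl, pyridine, CH2Cl2, 0 °C → rt
Reagents that add atoms: propanoyl chloride, CCC(=O)Cl
Why: Pudovik hydrophosphonylation of the highly electrophilic glyoxylate is run without added base to avoid phosphonate-to-phosphate rearrangement, and the α-hydroxyphosphonate is O-acylated in the same flask under weakly basic conditions.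

Step 16
Reactants: 25 (2R,6R,7E,9Z)-13-(furan-3-yl)-2,6,10-trimethyltrideca-7,9-dienal; 29 ethyl 2-(diphenoxyphosphoryl)-2-(propanoyloxy)acetate
Product: 30 ethyl (2E,4R,8R,9E,11Z)-15-(furan-3-yl)-4,8,12-trimethyl-2-(propanoyloxy)pentadeca-2,9,11-trienoate
Conditions: 29, NaH, THF, 0 °C; then 25, −78 → −20 °C
Reagents that add atoms: none
Why: Horner–Wadsworth–Emmons olefination in its Ando form: the electron-poor diphenyl phosphonate makes oxaphosphetane collapse fast and irreversible, so the kinetic adduct should give the alkene with C4 cis to the ester carbon (2E by the sequence rule), and the pre-formed sodium phosphonate leaves no free base to enolise the aldehyde.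

Step 17
Reactants: 30 ethyl (2E,4R,8R,9E,11Z)-15-(furan-3-yl)-4,8,12-trimethyl-2-(propanoyloxy)pentadeca-2,9,11-trienoate
Product: 31 (5E)-5-[(2R,6R,7E,9Z)-13-(furan-3-yl)-2,6,10-trimethyltrideca-7,9-dien-1-ylidene]-4-hydroxy-3-methylfuran-2(5H)-one
Conditions: LiN(SiMe3)2 (2.5 equiv), THF, −78 → −20 °C; then 1 M HCl, 0 °C, dim light
Reagents that add atoms: none
Why: Dieckmann (Claisen-type) closure: the amide base enolises the propanoate CH2, which is kinetically far more accessible than the tertiary C4–H, and the enolate attacks the neighbouring ethyl ester in a five-membered closure driven by formation of the tetronate anion, so the 2E enol ester should become the 5E ylidene with the adjacent methyl centre untouched.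

Compound list
1 | diethyl malonate | CCOC(=O)CC(=O)OCC | starting material
2 | 1,3-dibromopropane | BrCCCBr | starting material
3 | tetraethyl pentane-1,1,5,5-tetracarboxylate | CCOC(=O)C(CCCC(C(=O)OCC)C(=O)OCC)C(=O)OCC | intermediate
4 | pentane-1,1,5,5-tetracarboxylic acid | OC(=O)C(CCCC(C(=O)O)C(=O)O)C(=O)O | intermediate
5 | 2,6-dimethylideneheptanedioic acid | OC(=O)C(=C)CCCC(=C)C(=O)O | intermediate
6 | (2R,6R)-2,6-dimethylheptanedioic acid | OC(=O)[C@H](C)CCC[C@@H](C)C(=O)O | intermediate
7 | (2R,6R)-2,6-dimethylheptane-1,7-diol | OC[C@H](C)CCC[C@@H](C)CO | intermediate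
8 | (2R,6R)-7-[(tert-butyldimethylsilyl)oxy]-2,6-dimethylheptan-1-ol | CC(C)(C)[Si](C)(C)OC[C@H](C)CCC[C@@H](C)CO | intermediate
9 | (2R,6R)-7-[(tert-butyldimethylsilyl)oxy]-2,6-dimethylheptanal | CC(C)(C)[Si](C)(C)OC[C@H](C)CCC[C@@H](C)C=O | intermediate
10 | tert-butyl{[(2R,6R,7E)-8-iodo-2,6-dimethyloct-7-en-1-yl]oxy}dimethylsilane | CC(C)(C)[Si](C)(C)OC[C@H](C)CCC[C@@H](C)/C=C/I | intermediate
11 | 3-bromofuran | Brc1ccoc1 | starting material
12 | oxetane | C1COC1 | starting material
13 | 3-lithiofuran | [Li]c1ccoc1 | intermediate (not isolated)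
14 | 3-(furan-3-yl)propan-1-ol | OCCCc1ccoc1 | intermediate
15 | 3-(3-bromopropyl)furan | BrCCCc1ccoc1 | intermediate
16 | propyne | CC#C | starting material
17 | [3-(furan-3-yl)propyl]magnesium bromide | Br[Mg]CCCc1ccoc1 | intermediate (not isolated)
18 | [3-(furan-3-yl)propyl]copper (MgBr2 complex) | [Cu]CCCc1ccoc1 | intermediate (not isolated)
19 | [(1Z)-5-(furan-3-yl)-2-methylpent-1-en-1-yl]copper | [Cu]/C=C(/C)CCCc1ccoc1 | intermediate (not isolated)
20 | 3-[(4Z)-5-iodo-4-methylpent-4-en-1-yl]furan | I/C=C(/C)CCCc1ccoc1 | intermediate
21 | [(1Z)-5-(furan-3-yl)-2-methylpent-1-en-1-yl]lithium | [Li]/C=C(/C)CCCc1ccoc1 | intermediate (not isolated)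
22 | chloro[(1Z)-5-(furan-3-yl)-2-methylpent-1-en-1-yl]zinc | Cl[Zn]/C=C(/C)CCCc1ccoc1 | intermediate (not isolated)
23 | tert-butyl{[(2R,6R,7E,9Z)-13-(furan-3-yl)-2,6,10-trimethyltrideca-7,9-dien-1-yl]oxy}dimethylsilane | CC(C)(C)[Si](C)(C)OC[C@H](C)CCC[C@@H](C)/C=C/C=C(/C)CCCc1ccoc1 | intermediate
24 | (2R,6R,7E,9Z)-13-(furan-3-yl)-2,6,10-trimethyltrideca-7,9-dien-1-ol | OC[C@H](C)CCC[C@@H](C)/C=C/C=C(/C)CCCc1ccoc1 | intermediate
25 | (2R,6R,7E,9Z)-13-(furan-3-yl)-2,6,10-trimethyltrideca-7,9-dienal | O=C[C@H](C)CCC[C@@H](C)/C=C/C=C(/C)CCCc1ccoc1 | intermediate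
26 | ethyl glyoxylate | CCOC(=O)C=O | starting material
27 | diphenyl phosphite | O=[PH](Oc1ccccc1)Oc1ccccc1 | starting material
28 | ethyl 2-(diphenoxyphosphoryl)-2-hydroxyacetate | CCOC(=O)C(O)P(=O)(Oc1ccccc1)Oc1ccccc1 | intermediate (not isolated)
29 | ethyl 2-(diphenoxyphosphoryl)-2-(propanoyloxy)acetate | CCOC(=O)C(OC(=O)CC)P(=O)(Oc1ccccc1)Oc1ccccc1 | intermediate
30 | ethyl (2E,4R,8R,9E,11Z)-15-(furan-3-yl)-4,8,12-trimethyl-2-(propanoyloxy)pentadeca-2,9,11-trienoate | CCOC(=O)/C(OC(=O)CC)=C\[C@H](C)CCC[C@@H](C)/C=C/C=C(/C)CCCc1ccoc1 | intermediate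
31 | (5E)-5-[(2R,6R,7E,9Z)-13-(furan-3-yl)-2,6,10-trimethyltrideca-7,9-dien-1-ylidene]-4-hydroxy-3-methylfuran-2(5H)-one (CNP0389221.7) | CC1=C(O)/C(=C\[C@H](C)CCC[C@@H](C)/C=C/C=C(/C)CCCc2ccoc2)OC1=O | target

Total step count: 17. Longest linear sequence: 13 steps (steps 1–8, 12–14, 16 and 17).

Steps most likely to fail

Step 16 (Ando-type olefination). The acyloxy substituent may weaken the kinetic preference, so that the chain ends up cis to the acyloxy oxygen instead of the ester carbon, or the aldehyde may enolise and lose its α-methyl configuration. The fallback makes the ring first and sets out from aldehyde 25. Commercial 3-methyltetronic acid would be O-methylated (Me2SO4, K2CO3) to 4-methoxy-3-methylfuran-2(5H)-one F5 and brominated at C5 (NBS, radical initiation) to 5-bromo-4-methoxy-3-methylfuran-2(5H)-one F6. Quaternisation with PPh3 would give (4-methoxy-3-methyl-5-oxo-2,5-dihydrofuran-2-yl)triphenylphosphonium bromide F7, which KOt-Bu in THF would convert in the flask into 4-methoxy-3-methyl-5-(triphenyl-λ5-phosphanylidene)furan-2(5H)-one F8. Wittig olefination of aldehyde 25 with this stabilised ylide should give the geometric isomers of the 4-O-methyl tetronate, from which (5E)-5-[(2R,6R,7E,9Z)-13-(furan-3-yl)-2,6,10-trimethyltrideca-7,9-dien-1-ylidene]-4-methoxy-3-methylfuran-2(5H)-one F9 would be separated by chromatography. Thiolate demethylation (n-PrSLi, HMPA, rt) would then come back to the route at target 31. This detour leaves out step 17 as well, so it also answers any loss of geometry or of the C7 configuration during the base-mediated ring closure.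

Step 4 (key hydrogenation). Enantioface discrimination at the alkyl-substituted acrylic acid termini may be too low, or the exo-methylene groups may migrate into the chain before reduction, so that more meso diacid forms than recrystallisation can remove. The fallback sets both centres by auxiliary control and sets out from tetraacid 4. Thermal twofold decarboxylation (neat, 160 °C) would give heptanedioic acid F1, and (COCl)2 with catalytic DMF would give heptanedioyl dichloride F2. N-Acylation of lithiated (R)-4-benzyl-1,3-oxazolidin-2-one (n-BuLi, THF, −78 °C) would give (4R,4'R)-3,3'-heptanedioylbis(4-benzyl-1,3-oxazolidin-2-one) F3. Twofold oxazolidinone enolate alkylation (NaN(SiMe3)2, MeI, THF, −78 °C), in which methyl iodide attacks each chelated Z-enolate on the face away from the benzyl group, should give (4R,4'R)-3,3'-[(2R,6R)-2,6-dimethylheptanedioyl]bis(4-benzyl-1,3-oxazolidin-2-one) F4. Reductive removal of the auxiliary with LiBH4 (wet Et2O, 0 °C) would come back to the route at diol 7.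

Step 11 (carbocupration). Wurtz coupling during Grignard formation, thermal decomposition of the primary alkylcopper, or metalation of propyne in place of addition may starve the sequence of the Z-iodide. The fallback builds the Z-trisubstituted alkene by bromoboration and cross-coupling and sets out from bromide 15 and propyne 16. Zinc insertion (Zn dust, LiCl, THF) into bromide 15 would give [3-(furan-3-yl)propyl]zinc bromide F10. Syn-bromoboration of propyne 16 (BBr3, CH2Cl2, −78 °C) would give dibromo[(1Z)-2-bromoprop-1-en-1-yl]borane F11, esterified in the same flask with pinacol to 2-[(1Z)-2-bromoprop-1-en-1-yl]-4,4,5,5-tetramethyl-1,3,2-dioxaborolane F12. Negishi coupling of F10 with F12 (Pd[P(t-Bu)3]2, THF), with retention at the alkenyl bromide, should give 2-[(1Z)-5-(furan-3-yl)-2-methylpent-1-en-1-yl]-4,4,5,5-tetramethyl-1,3,2-dioxaborolane F13. Suzuki coupling of F13 with iodide 10 (Pd(PPh3)4, aq. K3PO4, THF) would come back to the route at diene 23, replacing steps 11 and 12.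

Further compounds
F1 | step 4 | heptanedioic acid | OC(=O)CCCCCC(=O)O
F2 | step 4 | heptanedioyl dichloride | ClC(=O)CCCCCC(=O)Cl
F3 | step 4 | (4R,4'R)-3,3'-heptanedioylbis(4-benzyl-1,3-oxazolidin-2-one) | O=C(CCCCCC(=O)N1[C@H](Cc2ccccc2)COC1=O)N1[C@H](Cc2ccccc2)COC1=O
F4 | step 4 | (4R,4'R)-3,3'-[(2R,6R)-2,6-dimethylheptanedioyl]bis(4-benzyl-1,3-oxazolidin-2-one) | O=C([C@H](C)CCC[C@@H](C)C(=O)N1[C@H](Cc2ccccc2)COC1=O)N1[C@H](Cc2ccccc2)COC1=O
F5 | step 16 | 4-methoxy-3-methylfuran-2(5H)-one | COC1=C(C)C(=O)OC1
F6 | step 16 | 5-bromo-4-methoxy-3-methylfuran-2(5H)-one | COC1=C(C)C(=O)OC1Br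
F7 | step 16 | (4-methoxy-3-methyl-5-oxo-2,5-dihydrofuran-2-yl)triphenylphosphonium bromide | COC1=C(C)C(=O)OC1[P+](c1ccccc1)(c1ccccc1)c1ccccc1.[Br-]
F8 | step 16 | 4-methoxy-3-methyl-5-(triphenyl-λ5-phosphanylidene)furan-2(5H)-one | COC1=C(C)C(=O)OC1=P(c1ccccc1)(c1ccccc1)c1ccccc1
F9 | step 16 | (5E)-5-[(2R,6R,7E,9Z)-13-(furan-3-yl)-2,6,10-trimethyltrideca-7,9-dien-1-ylidene]-4-methoxy-3-methylfuran-2(5H)-one | CC1=C(OC)/C(=C\[C@H](C)CCC[C@@H](C)/C=C/C=C(/C)CCCc2ccoc2)OC1=O
F10 | step 11 | [3-(furan-3-yl)propyl]zinc bromide | Br[Zn]CCCc1ccoc1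
F11 | step 11 | dibromo[(1Z)-2-bromoprop-1-en-1-yl]borane | C/C(Br)=C/B(Br)Br
F12 | step 11 | 2-[(1Z)-2-bromoprop-1-en-1-yl]-4,4,5,5-tetramethyl-1,3,2-dioxaborolane | C/C(Br)=C/B1OC(C)(C)C(C)(C)O1
F13 | step 11 | 2-[(1Z)-5-(furan-3-yl)-2-methylpent-1-en-1-yl]-4,4,5,5-tetramethyl-1,3,2-dioxaborolane | C/C(CCCc1ccoc1)=C/B1OC(C)(C)C(C)(C)O1
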